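The vessel is closed, stirred and held at one temperature, and in it Xa and Xb turn into Xp with Xc as catalyst. Here is what has been run, with larch as the next flask.

| flask | Xa | Xb | Xc | Xp | time |
|---|---|---|---|---|---|
| cedar | 0.100 M | 0.200 M | 0.00300 M |  |  |
| elm | 0.100 M | 0.200 M | 0.00450 M |  |  |
| maple | 0.150 M | 0.200 M | 0.00300 M |  |  |
| ash | 0.100 M | 0.200 M | 0.00300 M | 0.0500 M |  |
| larch | 0.100 M | 0.0660 M | 0.00600 M |  | 33 min |

| run | time / min | [Xa] / M |
|---|---|---|
| cedar run | 1.3 | 0.0986 |
| cedar run | 2.1 | 0.0999 |
| cedar run | 3.3 | 0.0972 |
| cedar run | 5.2 | 0.0967 |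
| cedar run | 8.3 | 0.0931 |
| cedar run | 13 | 0.0804 |
| cedar run | 21 | 0.0531 |
| cedar run | 33 | 0.0171 |
| elm run | 1.3 | 0.0983 |
| elm run | 2.1 | 0.0995 |
| elm run | 3.3 | 0.0992 |
| elm run | 5.2 | 0.0958 |
| elm run | 8.3 | 0.0897 |
| elm run | 13 | 0.0782 |
| elm run | 21 | 0.0476 |
| elm run | 33 | 0.0163 |
| maple run | 1.3 | 0.1493 |
| maple run | 2.1 | 0.1482 |
| maple run | 3.3 | 0.1477 |
| maple run | 5.2 | 0.1450 |
| maple run | 8.3 | 0.1364 |
| maple run | 13 | 0.1086 |
| maple run | 21 | 0.0518 |
| maple run | 33 | 0.0163 |
| ash run | 1.3 | 0.0880 |
| ash run | 2.1 | 0.0782 |
| ash run | 3.3 | 0.0665 |
| ash run | 5.2 | 0.0517 |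
| ash run | 8.3 | 0.0327 |
| ash run | 13 | 0.0153 |
| ash run | 21 | 0.0045 |
| ash run | 33 | 4 × 10⁻⁴ |

(readings scatter by 0.001 M)

- reaction order in [Xc] at the outset, round the charge of the cedar run, defined at two percent of the Xa turned into Xp
- reaction order in [Xa] at the outset, round the charge of the cedar run, defined at two percent of the Xa turned into Xp (one fixed amount of Xp, the same in the runs compared)
- Xa in the larch run at 33 min, as a share of the Xa charged

- Overall: Xa + Xb -> Xp, with Xc as catalyst.
- Constant volume, constant temperature.
- "The second partner" is Xb.
- An order is taken over about fifteen percent of the charge, up and down.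

You have to decide whether larch goes in as written, and whether its reading at 33 min can be taken as its end state. Ask first what that end state must be. Xa and Xb go one for one in the overall equation and larch holds less Xb than Xa, so Xb is the limiting reagent, and that equation leaves 34.0 % of the Xa once Xb is used up. Allowing for one Xa held on each Xc, I take the floor as 28.0 % of the charge.

Then ask how fast it gets there. Ash, seeded with Xp, has lost 33.5 % of its Xa by 3.3 min, far more than the 2.80 % of cedar. So Xp speeds its own making. This is autocatalysis, a loop that acts like an unstable first-order system. Take its rate as proportional to Xa, Xb and Xp together. Dividing the fall of ln Xa per minute in ash by Xb and Xp at the middle of a stretch gives 9.44 /M²/min on the early stretch and 10.0 /M²/min on the later one, although Xb was falling. Their mean is what I carry: the loop constant, the rate of the loop divided by the product of the three concentrations, 9.72 /M²/min. One over this constant, Xa and Xb is your time constant, the time in which Xp would grow by a factor e. At the start it is 5.14 min in cedar but 15.6 min in larch.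

The loop needs a seed, which I take as a steady trickle through the catalyst, so that the Xp made is trickle times time constant times (e^(t/time constant) minus one), with the time constant taken at the halfway composition. Cedar has turned 19.6 % of its charge by 13 min, and with a halfway time constant of 6.00 min that gives a trickle of 4.22 × 10⁻⁴ M/min. Elm, at 21.8 % by the same time, gives 1.14 times that trickle on 1.50 times the Xc. What less Xb does to the trickle no run shows, so for larch I assume the two effects cancel and keep the trickle of cedar.

Guess that half the Xb of larch gets used. The halfway time constant is then 24.9 min, the window is 1.33 time constants, and 29.1 % of the charge turns. My reckoning leaves 70.9 % of the Xa, well above the floor. So charge larch as written, and read its 33 min sample as mid-course, not as an end.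

The forecast says 0.2 for the order in Xc, 0.95 for the order in Xa and 62 % for larch, noting that “no run varied Xb”.

The flask gives 69.4 % of the Xa in larch at 33 min, with orders 0.88 in Xa and 0.32 in Xc, and elm runs at 1.1 times the rate of cedar at equal Xp made.

    Xc + Xa → E + Xh (6.360 /M/min)
    E + Xb → Xp + Xc (2.790 /M/min)
    2 Xc ⇌ Xc2, settled at all times (1390 /M)
    Xa + Xb + Xp → 2 Xp (9.720 /M²/min)

Halfway to what larch really turned, the loop constant gives a time constant of 24.0 min, so the window held 1.38 time constants. On maple, with the trickle of cedar and the halfway composition, the same constant puts half the charge made at 19.6 min, and the flask takes 17.6 min.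

The readings were computed on assumed constants; the scatter is artificial.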